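The green run and the ochre run, both under the same feed, are the basis for the flask below.

| flask | substrate | partner | free catalyst | remark | time |
|---|---|---|---|---|---|
| green | 20 mM (fed, over 20 min) | 1.8 equiv | 0.055 mol% | run made earlier |  |
| ochre | 20 mM (fed, over 20 min) | 1.8 equiv | 0.083 mol% | run made earlier |  |
| flask | 20 mM (fed, over 20 min) | 1.80 equiv | 0.11 mol% |  | 20 min |

| run | time / min | target / % | substrate / % |
|---|---|---|---|
| green | 2.00 | 0.5 | 11.0 |
| green | 4.00 | 4.3 | 17.9 |
| green | 10.0 | 5.7 | 46.3 |
| green | 25.0 | 15.1 | 84.3 |
| ochre | 3.00 | 0.5 | 14.8 |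
| ochre | 8.00 | 4.7 | 34.7 |
| ochre | 15.0 | 9.2 | 64.8 |
| ochre | 25.0 | 18.1 | 80.3 |

(standard deviation of a reading: 1 percentage point)

1. concentration of target at 20 min, in mM
2. concentration of substrate at 20 min, in mM

- percentages count the whole charge, also what has not yet gone in

Counted in turnovers per minute, target per catalyst charged, green averaged 10.4 min⁻¹ up to 10.0 min, while ochre averaged 7.39 min⁻¹ up to 15.0 min, fewer per catalyst at its higher loading. My own assumption is that the rate of target rises with the square root of the loading, so the fraction of the charge made as target per minute, divided by the square root of the loading, gives 0.243 min⁻¹ for green and 0.213 min⁻¹ for ochre, each from a reading with a scatter of 1 percentage point. Their mean, 0.228 min⁻¹, is the root-loading rate G, read during the feed, with feed and charge held. My own reckoning from G gives the flask 3.02 mM of target, and, with the feed complete, 17.0 mM of substrate.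

The forecast says 3.2 mM of target (2.8 mM to 3.9 mM) and 16.8 mM of substrate (16 mM to 17.2 mM), its target above mine, on the grounds that “the response is clearly sublinear”.

The flask gives [target] = 3.15 mM and [substrate] = 16.4 mM, so the forecast held on both.

    substrate + free catalyst ⇌ catalyst intermediate A (K = 400 M⁻¹, k = 5900 M⁻¹ min⁻¹)
    partner + catalyst intermediate A → catalyst intermediate B (k = 1900 M⁻¹ min⁻¹)
    catalyst intermediate B → by-product + catalyst intermediate C (k = 7700 min⁻¹)
    catalyst intermediate C → free catalyst + target (k = 2100 min⁻¹)
    substrate + target → side product (k = 0.680 M⁻¹ min⁻¹)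
    free catalyst + by-product ⇌ idle complex, settled at all times (K = 2100 M⁻¹)

At 20.0 min the idle complex, an off-cycle form, holds 75.4% of the catalyst, with 3.37 mM of by-product present. The flask has made 143 turnovers, and its own G is 0.237 min⁻¹, against 0.228 min⁻¹ from the runs.

For a neighbour flask charged with 0.044 mol% of free catalyst, G gives 1.91 mM of target. The simulation of that neighbour gives 1.85 mM.

The runs are simulated on assumed constants, noise included.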